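Everything rests on building ring B of flavone 1 (the 7-methoxy unit) by a Diels–Alder reaction. The key step exploits the 1',3',4' pattern of that ring: C1' carries the chromone carbon, C3' the hindered bond to C8 of flavone 2 and C4' an oxygen, which is the pattern of a 6-aryl-4-(methoxycarbonyl)cyclohex-2-enone. A 4-aryl-1-methoxy-3-silyloxybutadiene, whose aryl group is dibenzylated resorcinol (the future ring A of flavone 2), adds to methyl acrylate and forms C2'–C3' and C1'–C6' in one operation, so the crowded C3'–C8 bond enters as a simple benzylic bond. Dehydrogenation to the arene and two flavone annulations finish the synthesis.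

Key step: step 4

Remark: the C3'–C8 biaryl axis carries only three small ortho substituents and is taken as freely rotating, so the target has no stereochemical element; compounds 7, 8 and 19 are racemic.

Step 1
Reactants: 1 2-bromoresorcinol
Product: 2 1,3-bis(benzyloxy)-2-bromobenzene
Conditions: BnBr (2.2 equiv), K2CO3, DMF, 60 °C
Reagents that add atoms: benzyl bromide, BrCc1ccccc1
Why: Williamson ether synthesis, in which both phenoxides of 1 attack benzyl bromide by SN2 while the aryl bromide is inert to carbonate.

Step 2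
Reactants: 2 1,3-bis(benzyloxy)-2-bromobenzene, 3 (E)-4-methoxybut-3-en-2-one (2 equiv)
Product: 4 (3E)-1-[2,6-bis(benzyloxy)phenyl]-4-methoxybut-3-en-2-one
Conditions: Pd(OAc)2 (3 mol%), XPhos (6 mol%), K3PO4, toluene, 80 °C
Reagents that add atoms: none
Why: Palladium-catalysed α-arylation of a ketone enolate, in which the methyl group is the only enolisable position of 3, the bulky biaryl phosphine lets zerovalent palladium insert into the hindered electron-rich C–Br bond and promotes reductive elimination, the mild phosphate base keeps the enolate concentration low enough to limit self-condensation of the vinylogous ester, and the two ortho benzyloxy groups block a second arylation.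

Step 3
Reactants: 4 (3E)-1-[2,6-bis(benzyloxy)phenyl]-4-methoxybut-3-en-2-one
Product: 5 (1E,3Z)-4-[2,6-bis(benzyloxy)phenyl]-3-[(tert-butyldimethylsilyl)oxy]-1-methoxybuta-1,3-diene
Conditions: TBSOTf, Et3N, CH2Cl2, 0 °C
Reagents that add atoms: tert-butyldimethylsilyl trifluoromethanesulfonate, CC(C)(C)[Si](C)(C)OS(=O)(=O)C(F)(F)F
Why: Soft enolisation (silyl triflate and amine) removes a doubly activated benzylic proton and should give the thermodynamically preferred (3Z) silyl dienol ether, with the aryl group cis to the silyloxy group and trans to the vinyl chain as the cycloaddition requires; the tert-butyldimethylsilyl ether is chosen over a trimethylsilyl ether so that 5 can be filtered through basic alumina and withstands prolonged heating.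

Step 4
Reactants: 5 (1E,3Z)-4-[2,6-bis(benzyloxy)phenyl]-3-[(tert-butyldimethylsilyl)oxy]-1-methoxybuta-1,3-diene, 6 methyl acrylate
Product: 8 methyl 5-[2,6-bis(benzyloxy)phenyl]-4-oxocyclohex-2-ene-1-carboxylate, via cycloadduct 7 (not isolated)
Conditions: 6 (10 equiv), BHT (cat.), toluene, 110 °C, sealed tube; then 1 M HCl, THF, 0 °C to rt
Reagents that add atoms: none
Why: Normal-electron-demand Diels–Alder reaction, concerted but asynchronous: the HOMO of the doubly oxygenated diene has its largest coefficient at the aryl-bearing C4, which bonds first to the β-carbon of the acrylate while C1 joins the α-carbon, and aqueous acid then hydrolyses the silyl enol ether of 7 and eliminates methanol to give the enone. The closest known reaction type is the cycloaddition of 1-methoxy-3-silyloxybutadienes with acrylates. Ring B is closed as a six-membered carbocycle by suprafacial [4+2] cycloaddition of a four-carbon and a two-carbon unit, both new bonds (C2'–C3' and C1'–C6') forming in one transition state. The stereocentres of 7 (C1, C2 and C5 of the cyclohexene) follow from uncontrolled endo/exo approach, the two that remain in 8 (C1 and C5) are epimerisable, and all are erased in step 5, so a racemic mixture of diastereomers is acceptable. The step needs only regioselectivity, which is secured because the methoxy group at C1 and the silyloxy group at C3 polarise the diene in the same sense while the aryl group is twisted out of conjugation; the (3Z) geometry keeps the aryl group on the outside of the s-cis diene, so the reactive conformer is accessible.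

Step 5
Reactants: 8 methyl 5-[2,6-bis(benzyloxy)phenyl]-4-oxocyclohex-2-ene-1-carboxylate
Product: 9 methyl 3-[2,6-bis(benzyloxy)phenyl]-4-hydroxybenzoate
Conditions: DDQ (1.2 equiv), 1,4-dioxane, 80 °C
Reagents that add atoms: none
Why: Dehydrogenative aromatisation, in which DDQ abstracts hydride from the enol form of 8 and proton loss gives a cyclohexadienone that tautomerises irreversibly to the phenol, while the benzyl aryl ethers (not activated like 4-methoxybenzyl ethers) should survive under anhydrous conditions.

Step 6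
Reactants: 9 methyl 3-[2,6-bis(benzyloxy)phenyl]-4-hydroxybenzoate
Product: 10 methyl 3-[2,6-bis(benzyloxy)phenyl]-4-methoxybenzoate
Conditions: MeI, K2CO3, DMF, rt
Reagents that add atoms: iodomethane, CI
Why: Williamson O-methylation of the phenoxide by SN2 on iodomethane, with the ester and the benzyl ethers inert.

Step 7
Reactants: 10 methyl 3-[2,6-bis(benzyloxy)phenyl]-4-methoxybenzoate, 11 paeonol (1-(2-hydroxy-4-methoxyphenyl)ethan-1-one)
Product: 13 2-{3-[2,6-bis(benzyloxy)phenyl]-4-methoxyphenyl}-7-methoxy-4H-chromen-4-one, via β-diketone 12 (not isolated)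
Conditions: 11, LiN(SiMe3)2 (3.5 equiv), THF, −78 to −10 °C; 10, −78 °C to rt; AcOH; then TsOH·H2O (cat.), toluene, 90 °C
Reagents that add atoms: none
Why: Crossed Claisen condensation of the dilithiated (phenoxide–enolate) form of 11 with the non-enolisable aryl ester 10, driven by deprotonation of the β-diketone, followed by acid-catalysed cyclodehydration of the 2-hydroxyaryl diketone to the 4-pyranone ring (the diketone route to flavones known from Baker–Venkataraman chemistry); catalytic sulfonic acid in toluene should leave the benzyl ethers intact.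

Step 8
Reactants: 13 2-{3-[2,6-bis(benzyloxy)phenyl]-4-methoxyphenyl}-7-methoxy-4H-chromen-4-one
Product: 14 2-[3-(2,6-dihydroxyphenyl)-4-methoxyphenyl]-7-methoxy-4H-chromen-4-one
Conditions: H2 (1 atm), 10% Pd/C, EtOAc/MeOH, rt
Reagents that add atoms: none
Why: Catalytic hydrogenolysis of the two benzyl aryl ethers, under which the conjugated C2–C3 double bond of the flavone and the aryl methyl ethers should not be reduced at room temperature and one atmosphere.

Step 9
Reactants: 14 2-[3-(2,6-dihydroxyphenyl)-4-methoxyphenyl]-7-methoxy-4H-chromen-4-one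
Product: 16 2-[3-(3-acetyl-2,6-dihydroxyphenyl)-4-methoxyphenyl]-7-methoxy-4H-chromen-4-one, via difluoroboron chelate 15 (not isolated)
Conditions: AcOH, BF3·OEt2, 90 °C; then aq. NaOAc, EtOH, 70 °C
Reagents that add atoms: acetic acid, CC(=O)O
Why: Boron trifluoride-mediated Friedel–Crafts C-acetylation (Nencki-type acylation) of the resorcinol ring, which can only occur ortho to one hydroxyl and para to the other (the two such positions are equivalent by symmetry), the ketone being held as a difluoroboron chelate that stops a second acylation and is hydrolysed on work-up, while the flavone rings are deactivated by the boron-complexed carbonyl.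

Step 10
Reactants: 16 2-[3-(3-acetyl-2,6-dihydroxyphenyl)-4-methoxyphenyl]-7-methoxy-4H-chromen-4-one, 17 4-hydroxybenzaldehyde
Product: 18 2-{3-[2,6-dihydroxy-3-[(2E)-3-(4-hydroxyphenyl)prop-2-enoyl]phenyl]-4-methoxyphenyl}-7-methoxy-4H-chromen-4-one
Conditions: 17 (1.5 equiv), HCl (4 M in 1,4-dioxane), EtOH, rt
Reagents that add atoms: none
Why: Acid-catalysed Claisen–Schmidt (crossed aldol) condensation between the enol of the acetophenone and the protonated non-enolisable aldehyde, with dehydration to the conjugated (E)-alkene under thermodynamic control; acid in place of hydroxide needs no phenol protection and spares the pyranone of flavone 1 from ring opening, and any flavanone 19 formed by early ring closure converges on the same product in step 11.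

Step 11
Reactants: 18 2-{3-[2,6-dihydroxy-3-[(2E)-3-(4-hydroxyphenyl)prop-2-enoyl]phenyl]-4-methoxyphenyl}-7-methoxy-4H-chromen-4-one
Product: 20 7-hydroxy-2-(4-hydroxyphenyl)-8-[2-methoxy-5-(7-methoxy-4-oxo-4H-chromen-2-yl)phenyl]-4H-chromen-4-one, via flavanone 19 (not isolated)
Conditions: I2 (10 mol%), DMSO, 120 °C
Reagents that add atoms: none
Why: Iodine-catalysed oxidative cyclisation of a 2'-hydroxychalcone, in which oxa-Michael addition of the chelated ortho hydroxyl (the only one able to reach the β-carbon) gives flavanone 19, and α-iodination with loss of HI gives the flavone while DMSO reoxidises the iodide, so that O1 ends beside the biaryl carbon (C8) and the free hydroxyl at C7.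

Compound list
1 | 2-bromoresorcinol (2-bromobenzene-1,3-diol) | Oc1cccc(O)c1Br | starting material
2 | 1,3-bis(benzyloxy)-2-bromobenzene | Brc1c(OCc2ccccc2)cccc1OCc1ccccc1 | intermediate
3 | (E)-4-methoxybut-3-en-2-one | CO/C=C/C(C)=O | starting material
4 | (3E)-1-[2,6-bis(benzyloxy)phenyl]-4-methoxybut-3-en-2-one | CO/C=C/C(=O)Cc1c(OCc2ccccc2)cccc1OCc1ccccc1 | intermediate
5 | (1E,3Z)-4-[2,6-bis(benzyloxy)phenyl]-3-[(tert-butyldimethylsilyl)oxy]-1-methoxybuta-1,3-diene | CO/C=C/C(O[Si](C)(C)C(C)(C)C)=C/c1c(OCc2ccccc2)cccc1OCc1ccccc1 | intermediate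
6 | methyl acrylate | C=CC(=O)OC | starting material
7 | methyl 5-[2,6-bis(benzyloxy)phenyl]-4-[(tert-butyldimethylsilyl)oxy]-2-methoxycyclohex-3-ene-1-carboxylate (racemic mixture of diastereomers, not isolated) | COC(=O)C1CC(c2c(OCc3ccccc3)cccc2OCc2ccccc2)C(O[Si](C)(C)C(C)(C)C)=CC1OC | intermediate
8 | methyl 5-[2,6-bis(benzyloxy)phenyl]-4-oxocyclohex-2-ene-1-carboxylate (racemic mixture of cis and trans diastereomers) | COC(=O)C1C=CC(=O)C(c2c(OCc3ccccc3)cccc2OCc2ccccc2)C1 | intermediate
9 | methyl 3-[2,6-bis(benzyloxy)phenyl]-4-hydroxybenzoate | COC(=O)c1ccc(O)c(-c2c(OCc3ccccc3)cccc2OCc2ccccc2)c1 | intermediate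
10 | methyl 3-[2,6-bis(benzyloxy)phenyl]-4-methoxybenzoate | COC(=O)c1ccc(OC)c(-c2c(OCc3ccccc3)cccc2OCc2ccccc2)c1 | intermediate
11 | paeonol (1-(2-hydroxy-4-methoxyphenyl)ethan-1-one) | CC(=O)c1ccc(OC)cc1O | starting material
12 | 1-{3-[2,6-bis(benzyloxy)phenyl]-4-methoxyphenyl}-3-(2-hydroxy-4-methoxyphenyl)propane-1,3-dione (not isolated) | COc1ccc(C(=O)CC(=O)c2ccc(OC)c(-c3c(OCc4ccccc4)cccc3OCc3ccccc3)c2)c(O)c1 | intermediate
13 | 2-{3-[2,6-bis(benzyloxy)phenyl]-4-methoxyphenyl}-7-methoxy-4H-chromen-4-one | COc1ccc2c(=O)cc(-c3ccc(OC)c(-c4c(OCc5ccccc5)cccc4OCc4ccccc4)c3)oc2c1 | intermediate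
14 | 2-[3-(2,6-dihydroxyphenyl)-4-methoxyphenyl]-7-methoxy-4H-chromen-4-one | COc1ccc2c(=O)cc(-c3ccc(OC)c(-c4c(O)cccc4O)c3)oc2c1 | intermediate
15 | difluoroboron chelate of 16, boron bridging the 2-hydroxyl oxygen and the acetyl oxygen (not isolated) | CC1=[O+][B-](F)(F)Oc2c1ccc(O)c2-c1cc(-c2cc(=O)c3ccc(OC)cc3o2)ccc1OC | intermediate
16 | 2-[3-(3-acetyl-2,6-dihydroxyphenyl)-4-methoxyphenyl]-7-methoxy-4H-chromen-4-one | CC(=O)c1ccc(O)c(-c2cc(-c3cc(=O)c4ccc(OC)cc4o3)ccc2OC)c1O | intermediate
17 | 4-hydroxybenzaldehyde | O=Cc1ccc(O)cc1 | starting material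
18 | 2-{3-[2,6-dihydroxy-3-[(2E)-3-(4-hydroxyphenyl)prop-2-enoyl]phenyl]-4-methoxyphenyl}-7-methoxy-4H-chromen-4-one | O=C(/C=C/c1ccc(O)cc1)c1ccc(O)c(-c2cc(-c3cc(=O)c4ccc(OC)cc4o3)ccc2OC)c1O | intermediate
19 | 7-hydroxy-2-(4-hydroxyphenyl)-8-[2-methoxy-5-(7-methoxy-4-oxo-4H-chromen-2-yl)phenyl]-2,3-dihydro-4H-chromen-4-one (racemic at C2, not isolated) | O=C1CC(c2ccc(O)cc2)Oc2c1ccc(O)c2-c1cc(-c2cc(=O)c3ccc(OC)cc3o2)ccc1OC | intermediate
20 | 7-hydroxy-2-(4-hydroxyphenyl)-8-[2-methoxy-5-(7-methoxy-4-oxo-4H-chromen-2-yl)phenyl]-4H-chromen-4-one | COc1ccc2c(=O)cc(-c3ccc(OC)c(-c4c(O)ccc5c(=O)cc(-c6ccc(O)cc6)oc45)c3)oc2c1 | target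

Total step count: 11. Longest linear sequence: 11 steps (1 to 20); compounds 3, 6, 11 and 17 enter as purchased partners.

Steps most likely to fail

Step 4. The di-ortho-substituted aryl group shields the reacting diene terminus, so the cycloaddition may be slower than thermal decomposition of the diene or polymerisation of the acrylate. The fallback gives up the ring construction and forms the biaryl bond by cross-coupling. It sets out from bromide 2. Commercial methyl 3-bromo-4-methoxybenzoate is borylated (B2pin2, PdCl2(dppf), KOAc, 1,4-dioxane, 90 °C) to methyl 4-methoxy-3-(4,4,5,5-tetramethyl-1,3,2-dioxaborolan-2-yl)benzoate F1. Suzuki–Miyaura coupling of F1 with 2 (Pd(OAc)2, SPhos, K3PO4, toluene/H2O, 100 °C) should give the tri-ortho-substituted biaryl ester 10, where the route is rejoined and steps 2 to 6 are bypassed.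

Step 2. The vinylogous ester 3 may self-condense under base, and oxidative addition into the hindered, electron-rich bromide may be slow, so conversion could stall. The fallback builds the ketone from an arylacetic ester and sets out from 2. Negishi-type coupling with the Reformatsky reagent BrZnCH2CO2Et (Pd2(dba)3, XPhos, THF, 60 °C) should give ethyl [2,6-bis(benzyloxy)phenyl]acetate F2. Treatment with MeNH(OMe)·HCl and iPrMgCl (THF, −20 °C) gives the Weinreb amide 2-[2,6-bis(benzyloxy)phenyl]-N-methoxy-N-methylacetamide F3. Addition of HC≡CMgBr (THF, 0 °C, cold acidic quench) gives 1-[2,6-bis(benzyloxy)phenyl]but-3-yn-2-one F4. Conjugate addition of methanol (MeOH, cat. DABCO, rt) then gives the (E)-β-methoxy enone 4, where the route is rejoined.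

Step 10. Condensation may be incomplete, the product may partly close to the flavanone, and the electron-rich rings may undergo acid-promoted hydroxyalkylation by the aldehyde. The fallback replaces aldol chemistry by acylation and cyclodehydration and sets out from 16. Polylithiation (LiN(SiMe3)2, 5 equiv, THF, −78 °C) and C-acylation with commercial 4-(benzyloxy)benzoyl chloride should give 1-[4-(benzyloxy)phenyl]-3-{2,4-dihydroxy-3-[2-methoxy-5-(7-methoxy-4-oxo-4H-chromen-2-yl)phenyl]phenyl}propane-1,3-dione F5. Cyclodehydration (TsOH·H2O, toluene, 90 °C) gives 2-[4-(benzyloxy)phenyl]-7-hydroxy-8-[2-methoxy-5-(7-methoxy-4-oxo-4H-chromen-2-yl)phenyl]-4H-chromen-4-one F6. Hydrogenolysis (H2, 10% Pd/C, EtOAc/MeOH, rt) gives target 20, so step 11 is not needed.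

Further compounds
F1 | step 4 | methyl 4-methoxy-3-(4,4,5,5-tetramethyl-1,3,2-dioxaborolan-2-yl)benzoate | COC(=O)c1ccc(OC)c(B2OC(C)(C)C(C)(C)O2)c1
F2 | step 2 | ethyl [2,6-bis(benzyloxy)phenyl]acetate | CCOC(=O)Cc1c(OCc2ccccc2)cccc1OCc1ccccc1
F3 | step 2 | 2-[2,6-bis(benzyloxy)phenyl]-N-methoxy-N-methylacetamide | CON(C)C(=O)Cc1c(OCc2ccccc2)cccc1OCc1ccccc1
F4 | step 2 | 1-[2,6-bis(benzyloxy)phenyl]but-3-yn-2-one | C#CC(=O)Cc1c(OCc2ccccc2)cccc1OCc1ccccc1
F5 | step 10 | 1-[4-(benzyloxy)phenyl]-3-{2,4-dihydroxy-3-[2-methoxy-5-(7-methoxy-4-oxo-4H-chromen-2-yl)phenyl]phenyl}propane-1,3-dione | O=C(CC(=O)c1ccc(OCc2ccccc2)cc1)c1ccc(O)c(-c2cc(-c3cc(=O)c4ccc(OC)cc4o3)ccc2OC)c1O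
F6 | step 10 | 2-[4-(benzyloxy)phenyl]-7-hydroxy-8-[2-methoxy-5-(7-methoxy-4-oxo-4H-chromen-2-yl)phenyl]-4H-chromen-4-one | COc1ccc2c(=O)cc(-c3ccc(OC)c(-c4c(O)ccc5c(=O)cc(-c6ccc(OCc7ccccc7)cc6)oc45)c3)oc2c1
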